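**Plan**

1. Numbering: ring C1 (carries the side chain), C2 (CH2), C3/C4 (epoxide, CH3 on C4), C5/C6 (angelates); chain C7 (=C14H2), C8 (OAc), C9–C11 (prenyl unit).
2. Retrosynthetic cuts, in order: the two angelate C–O bonds, the two epoxide C–O bonds, the acetate, C7–C8 (alkenyl iodide plus 4-methylpent-3-enal), and last C1–C7.
3. Enabling feature: C1–C7 lies cis to the C6 oxygen and C2 is a CH2 beside the C3=C4 alkene that becomes the epoxide. This is a syn addition of C7 and H across C1=C2 of a cyclohexa-1,3-diene whose neighbouring C6 oxygen can carry a silicon tether.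
4. Forward order: dioxygenase cis-diol of 4-iodotoluene (carbocycle, C5/C6), deiodination, tether on C6–O, radical closure (temporary oxasilolane ring, C1–C7), ring opening, iododesilylation, chain joined at C7–C8, acetate, epoxide ring last, then both angelates.
5. Stereochemistry: C5/C6 from the enzyme, C1 from the tether, C8 from the ligand-controlled chromium addition, C3/C4 from hydroxyl-directed epoxidation, Z-enoates carried in from angelic acid.

Key step: step 6

Assumption: iodine, as the larger group, is taken to direct the dioxygenase in step 1, and the ligand antipode in step 10 is the one that places the alkenyl group on the Re face of 14 (C8 of 15 to be confirmed by Mosher ester analysis before going on).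

TBS = tert-butyldimethylsilyl.

**Route**

Step 1
Reactants: 1 4-iodotoluene
Product: 2 (1S,2S)-3-iodo-6-methylcyclohexa-3,5-diene-1,2-diol
Conditions: whole cells of P. putida UV4 (toluene dioxygenase), glucose, air, phosphate buffer pH 7.2, 30 °C; recrystallisation
Reagents that add atoms: dioxygen, O=O
Why: Enzymatic arene cis-dihydroxylation should place both oxygen atoms on one face next to the iodine-bearing carbon with the usual (1S,2S) sense, which fixes C5 and C6 of the target, and recrystallisation of 2 should make up any shortfall in enantiomeric purity.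

Step 2
Reactants: 2 (1S,2S)-3-iodo-6-methylcyclohexa-3,5-diene-1,2-diol
Product: 3 (1R,2S)-3-methylcyclohexa-3,5-diene-1,2-diol
Conditions: H2 (1 atm, stopped after one equivalent), Pd/C, NaOAc·3H2O, MeOH, rt
Reagents that add atoms: none
Why: Chemoselective catalytic hydrogenolysis of the weak vinylic C–I bond under acetate buffer should outrun reduction of the diene and leave the diol of the sense opposite to that formed from toluene itself, with both stereocentres untouched.

Step 3
Reactants: 4 chlorodimethylvinylsilane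
Product: 6 (1-bromoethenyl)chlorodimethylsilane, via chloro(1,2-dibromoethyl)dimethylsilane 5 (not isolated)
Conditions: Br2 (1.0 equiv), CH2Cl2, −78 → 0 °C; then PhNEt2, 100 °C, distillation
Reagents that add atoms: bromine, BrBr
Why: Bromine addition to the vinylsilane followed by amine-induced dehydrobromination removes the acidified proton next to silicon together with the distal bromide, the standard entry to 1-bromovinylsilanes, and a tertiary aniline base leaves the Si–Cl bond intact.

Step 4
Reactants: 3 (1R,2S)-3-methylcyclohexa-3,5-diene-1,2-diol; 6 (1-bromoethenyl)chlorodimethylsilane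
Product: 7 (1S,6R)-6-{[(1-bromoethenyl)dimethylsilyl]oxy}-2-methylcyclohexa-2,4-dien-1-ol
Conditions: Et3N, DMAP (cat.), CH2Cl2, −78 °C; filtration through Et3N-deactivated silica
Reagents that add atoms: none
Why: Base-mediated O-silylation with one equivalent of chlorosilane at low temperature should favour the C6 hydroxyl, which is remote from the ring methyl group, as is usual for silyl chlorides with 3-substituted cyclohexadiene cis-diols.

Step 5
Reactants: 7 (1S,6R)-6-{[(1-bromoethenyl)dimethylsilyl]oxy}-2-methylcyclohexa-2,4-dien-1-ol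
Product: 8 {[(1S,6R)-6-{[(1-bromoethenyl)dimethylsilyl]oxy}-2-methylcyclohexa-2,4-dien-1-yl]oxy}(tert-butyl)dimethylsilane
Conditions: TBSOTf, 2,6-lutidine, CH2Cl2, −78 °C
Reagents that add atoms: tert-butyldimethylsilyl triflate, CC(C)(C)[Si](C)(C)OS(=O)(=O)C(F)(F)F
Why: Silyl triflate silylation under a hindered pyridine base caps the more hindered C5 hydroxyl without acid or strong base, so the dienyl ether should neither aromatise nor lose the tether, and the tether can no longer migrate to C5–O.

Step 6
Reactants: 8 {[(1S,6R)-6-{[(1-bromoethenyl)dimethylsilyl]oxy}-2-methylcyclohexa-2,4-dien-1-yl]oxy}(tert-butyl)dimethylsilane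
Product: 9 (3aR,7S,7aR)-7-[(tert-butyldimethylsilyl)oxy]-2,2,6-trimethyl-3-methylidene-2,3,3a,4,7,7a-hexahydro-1,2-benzoxasilole
Conditions: Bu3SnH (1.3 equiv) and AIBN (cat.) added by syringe pump over 6 h, degassed PhH (0.01 M), 80 °C; KF work-up
Reagents that add atoms: none
Why: The stannyl radical abstracts bromine from 8 to give an α-silyl σ-vinyl radical at C7, which adds to the diene terminus C1, and the resulting C2–C3–C4 allyl radical takes hydrogen from Bu3SnH and passes the chain on. The closest known reaction type is the tin hydride-mediated silicon-tethered radical cyclisation of (1-bromovinyl)dimethylsilyl ethers of allylic alcohols, here applied to a dienyl alcohol. The one ring formed, the 1-oxa-2-silacyclopentane made of C7, C1, C6, O and Si, closes in the 5-exo-trig mode. The single new stereocentre, C1, is controlled by the O–Si tether anchored on C6, which can reach C1 only on the face of the C6 oxygen and so enforces cis ring fusion against the steric bias of the neighbouring silyl ethers. Attack at C1 and not at C2 is needed and is secured because 5-exo closure is kinetically preferred and alone leads to an allyl-stabilised radical, a stabilisation that also holds back the 3-exo ring-expansion drift towards a 6-endo skeleton. Hydrogen capture at C2 and not at C4 is needed and is secured because C2 is the secondary, less hindered terminus and its reduction leaves the trisubstituted C3=C4 alkene, whereas C4 is tertiary and flanked by the C5 silyl ether.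

Step 7
Reactants: 9 (3aR,7S,7aR)-7-[(tert-butyldimethylsilyl)oxy]-2,2,6-trimethyl-3-methylidene-2,3,3a,4,7,7a-hexahydro-1,2-benzoxasilole
Product: 11 {[(1R,2S,6R)-3-methyl-6-[1-(trimethylsilyl)ethenyl]cyclohex-3-ene-1,2-diyl]bis(oxy)}bis[tert-butyl(dimethyl)silane], via lithium alkoxide of the ring-opened vinylsilane 10 (not isolated)
Conditions: MeLi (1.3 equiv), THF, −78 → 0 °C; then TBSOTf (2 equiv), −78 → 0 °C
Reagents that add atoms: methyllithium, [Li]C; tert-butyldimethylsilyl triflate, CC(C)(C)[Si](C)(C)OS(=O)(=O)C(F)(F)F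
Why: Nucleophilic ring opening of the cyclic siloxane by MeLi at silicon (alkoxide as leaving group) turns the tether into a C7–SiMe3 vinylsilane, and silylation of the C6 lithium alkoxide in the same flask gives two identical silyl ethers, so that a 1,2-silyl shift would be without consequence.

Step 8
Reactants: 11 {[(1R,2S,6R)-3-methyl-6-[1-(trimethylsilyl)ethenyl]cyclohex-3-ene-1,2-diyl]bis(oxy)}bis[tert-butyl(dimethyl)silane]
Product: 12 {[(1R,2S,6R)-6-(1-iodoethenyl)-3-methylcyclohex-3-ene-1,2-diyl]bis(oxy)}bis[tert-butyl(dimethyl)silane]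
Conditions: NIS (1.1 equiv), 2,6-lutidine (0.3 equiv), (CF3)2CHOH/CH2Cl2, 0 °C, 10 min
Reagents that add atoms: N-iodosuccinimide, O=C1CCC(=O)N1I
Why: Electrophilic ipso-iododesilylation of the 2-silyl-1-alkene, strongly accelerated in hexafluoroisopropanol, replaces silicon by iodine, and one equivalent of NIS for minutes at 0 °C should spare the more hindered ring alkene, which is deactivated by its allylic oxygen.

Step 9
Reactants: 13 4-methylpent-3-en-1-ol
Product: 14 4-methylpent-3-enal
Conditions: Dess–Martin periodinane, NaHCO3, CH2Cl2, 0 °C → rt; filtered solution used at once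
Reagents that add atoms: none
Why: Dess–Martin oxidation under bicarbonate buffer should give the β,γ-unsaturated aldehyde without migration of the double bond into conjugation, and the volatile product is not stored.

Step 10
Reactants: 12 {[(1R,2S,6R)-6-(1-iodoethenyl)-3-methylcyclohex-3-ene-1,2-diyl]bis(oxy)}bis[tert-butyl(dimethyl)silane]; 14 4-methylpent-3-enal
Product: 15 (3S)-2-[(1S,5S,6R)-5,6-bis{[tert-butyl(dimethyl)silyl]oxy}-4-methylcyclohex-3-en-1-yl]-6-methylhepta-1,5-dien-3-ol
Conditions: CrCl2 (3 equiv), N-[2-(4-isopropyl-4,5-dihydro-1,3-oxazol-2-yl)-6-methylphenyl]methanesulfonamide (single antipode, 3.3 equiv), Et3N, THF, rt; then NiCl2 (cat.), 12, 14 (2 equiv), rt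
Reagents that add atoms: none
Why: Nozaki–Hiyama–Kishi coupling, in which the alkenyl iodide adds oxidatively to zerovalent nickel formed in situ, is transferred to trivalent chromium and adds to the aldehyde inside the chiral sulfonamide–chromium complex, so that Re-face attack sets C8 as S while silyl ethers and alkenes stay inert.

Step 11
Reactants: 15 (3S)-2-[(1S,5S,6R)-5,6-bis{[tert-butyl(dimethyl)silyl]oxy}-4-methylcyclohex-3-en-1-yl]-6-methylhepta-1,5-dien-3-ol
Product: 16 (3S)-2-[(1S,5S,6R)-5,6-bis{[tert-butyl(dimethyl)silyl]oxy}-4-methylcyclohex-3-en-1-yl]-6-methylhepta-1,5-dien-3-yl acetate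
Conditions: Ac2O, pyridine, DMAP (cat.), CH2Cl2, 0 °C → rt
Reagents that add atoms: acetic anhydride, CC(=O)OC(C)=O
Why: DMAP-catalysed acylation of the secondary allylic alcohol leaves the C8–O bond unbroken, so the configuration is retained.

Step 12
Reactants: 16 (3S)-2-[(1S,5S,6R)-5,6-bis{[tert-butyl(dimethyl)silyl]oxy}-4-methylcyclohex-3-en-1-yl]-6-methylhepta-1,5-dien-3-yl acetate
Product: 17 (3S)-2-[(1S,5S,6R)-5,6-dihydroxy-4-methylcyclohex-3-en-1-yl]-6-methylhepta-1,5-dien-3-yl acetate
Conditions: HF·pyridine, pyridine, THF, 0 °C → rt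
Reagents that add atoms: none
Why: Fluoride-mediated desilylation under buffered, non-basic conditions should cleave both Si–O bonds while the C8 acetate neither hydrolyses nor migrates.

Step 13
Reactants: 17 (3S)-2-[(1S,5S,6R)-5,6-dihydroxy-4-methylcyclohex-3-en-1-yl]-6-methylhepta-1,5-dien-3-yl acetate
Product: 18 (3S)-2-[(1S,3S,4R,5R,6R)-4,5-dihydroxy-6-methyl-7-oxabicyclo[4.1.0]heptan-3-yl]-6-methylhepta-1,5-dien-3-yl acetate
Conditions: VO(acac)2 (5 mol%), t-BuOOH (1.5 equiv, in decane), CH2Cl2, 0 °C → rt
Reagents that add atoms: tert-butyl hydroperoxide, CC(C)(C)OO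
Why: Hydroxyl-directed epoxidation, in which a vanadate ester of the allylic C5 hydroxyl or of the cis homoallylic C6 hydroxyl delivers oxygen to C3=C4 on the face of both hydroxyls and so sets C3 and C4, while the prenyl and 1,1-disubstituted alkenes, which lack a free allylic hydroxyl, should react far more slowly.

Step 14
Reactants: 18 (3S)-2-[(1S,3S,4R,5R,6R)-4,5-dihydroxy-6-methyl-7-oxabicyclo[4.1.0]heptan-3-yl]-6-methylhepta-1,5-dien-3-yl acetate; 19 angelic acid
Product: 21 (1S,2R,3R,4S,6S)-4-[(3S)-3-acetoxy-6-methylhepta-1,5-dien-2-yl]-1-methyl-7-oxabicyclo[4.1.0]heptane-2,3-diyl bis[(2Z)-2-methylbut-2-enoate], via angelic 2,4,6-trichlorobenzoic anhydride 20 (not isolated)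
Conditions: 19 (6 equiv), 2,4,6-trichlorobenzoyl chloride (6 equiv), Et3N, PhMe, rt, salt filtered off; then 18, PhMe, 80 °C
Reagents that add atoms: none
Why: Yamaguchi-type acylation through the mixed anhydride, run without a nucleophilic catalyst so that the Z-enoate is not isomerised to the tiglate, should esterify both hydroxyls, and the cis-epoxy alcohol cannot undergo Payne rearrangement because its alkoxide cannot reach the epoxide carbon from the rear.

**Compound list**

1 | 4-iodotoluene | Cc1ccc(I)cc1 | starting material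
2 | (1S,2S)-3-iodo-6-methylcyclohexa-3,5-diene-1,2-diol | IC1=CC=C(C)[C@H](O)[C@@H]1O | intermediate
3 | (1R,2S)-3-methylcyclohexa-3,5-diene-1,2-diol | C1=CC=C(C)[C@H](O)[C@@H]1O | intermediate
4 | chlorodimethylvinylsilane | C=C[Si](C)(C)Cl | starting material
5 | chloro(1,2-dibromoethyl)dimethylsilane (racemic) | BrCC(Br)[Si](C)(C)Cl | intermediate
6 | (1-bromoethenyl)chlorodimethylsilane | C=C(Br)[Si](C)(C)Cl | intermediate
7 | (1S,6R)-6-{[(1-bromoethenyl)dimethylsilyl]oxy}-2-methylcyclohexa-2,4-dien-1-ol (tether on C6–O, free C5–OH) | C1=CC=C(C)[C@H](O)[C@@H]1O[Si](C)(C)C(Br)=C | intermediate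
8 | {[(1S,6R)-6-{[(1-bromoethenyl)dimethylsilyl]oxy}-2-methylcyclohexa-2,4-dien-1-yl]oxy}(tert-butyl)dimethylsilane (radical precursor) | C1=CC=C(C)[C@H](O[Si](C)(C)C(C)(C)C)[C@@H]1O[Si](C)(C)C(Br)=C | intermediate
9 | (3aR,7S,7aR)-7-[(tert-butyldimethylsilyl)oxy]-2,2,6-trimethyl-3-methylidene-2,3,3a,4,7,7a-hexahydro-1,2-benzoxasilole (cis-fused oxasilolane) | C=C1[C@@H]2CC=C(C)[C@H](O[Si](C)(C)C(C)(C)C)[C@@H]2O[Si]1(C)C | intermediate
10 | lithium (1R,2S,6R)-2-[(tert-butyldimethylsilyl)oxy]-3-methyl-6-[1-(trimethylsilyl)ethenyl]cyclohex-3-en-1-olate | C=C([Si](C)(C)C)[C@@H]1CC=C(C)[C@H](O[Si](C)(C)C(C)(C)C)[C@@H]1[O-].[Li+] | intermediate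
11 | {[(1R,2S,6R)-3-methyl-6-[1-(trimethylsilyl)ethenyl]cyclohex-3-ene-1,2-diyl]bis(oxy)}bis[tert-butyl(dimethyl)silane] | C=C([Si](C)(C)C)[C@@H]1CC=C(C)[C@H](O[Si](C)(C)C(C)(C)C)[C@@H]1O[Si](C)(C)C(C)(C)C | intermediate
12 | {[(1R,2S,6R)-6-(1-iodoethenyl)-3-methylcyclohex-3-ene-1,2-diyl]bis(oxy)}bis[tert-butyl(dimethyl)silane] | C=C(I)[C@@H]1CC=C(C)[C@H](O[Si](C)(C)C(C)(C)C)[C@@H]1O[Si](C)(C)C(C)(C)C | intermediate
13 | 4-methylpent-3-en-1-ol | CC(C)=CCCO | starting material
14 | 4-methylpent-3-enal | CC(C)=CCC=O | intermediate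
15 | (3S)-2-[(1S,5S,6R)-5,6-bis{[tert-butyl(dimethyl)silyl]oxy}-4-methylcyclohex-3-en-1-yl]-6-methylhepta-1,5-dien-3-ol | C=C([C@H](CC=C(C)C)O)[C@@H]1CC=C(C)[C@H](O[Si](C)(C)C(C)(C)C)[C@@H]1O[Si](C)(C)C(C)(C)C | intermediate
16 | (3S)-2-[(1S,5S,6R)-5,6-bis{[tert-butyl(dimethyl)silyl]oxy}-4-methylcyclohex-3-en-1-yl]-6-methylhepta-1,5-dien-3-yl acetate | C=C([C@H](CC=C(C)C)OC(C)=O)[C@@H]1CC=C(C)[C@H](O[Si](C)(C)C(C)(C)C)[C@@H]1O[Si](C)(C)C(C)(C)C | intermediate
17 | (3S)-2-[(1S,5S,6R)-5,6-dihydroxy-4-methylcyclohex-3-en-1-yl]-6-methylhepta-1,5-dien-3-yl acetate | C=C([C@H](CC=C(C)C)OC(C)=O)[C@@H]1CC=C(C)[C@H](O)[C@@H]1O | intermediate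
18 | (3S)-2-[(1S,3S,4R,5R,6R)-4,5-dihydroxy-6-methyl-7-oxabicyclo[4.1.0]heptan-3-yl]-6-methylhepta-1,5-dien-3-yl acetate (epoxide cis to both hydroxyls) | C=C([C@H](CC=C(C)C)OC(C)=O)[C@@H]1C[C@@H]2O[C@]2(C)[C@H](O)[C@@H]1O | intermediate
19 | angelic acid, (2Z)-2-methylbut-2-enoic acid | C/C=C(/C)C(=O)O | starting material
20 | (2Z)-2-methylbut-2-enoic 2,4,6-trichlorobenzoic anhydride | C/C=C(/C)C(=O)OC(=O)c1c(Cl)cc(Cl)cc1Cl | intermediate
21 | (1S,2R,3R,4S,6S)-4-[(3S)-3-acetoxy-6-methylhepta-1,5-dien-2-yl]-1-methyl-7-oxabicyclo[4.1.0]heptane-2,3-diyl bis[(2Z)-2-methylbut-2-enoate] | C=C([C@H](CC=C(C)C)OC(C)=O)[C@@H]1C[C@@H]2O[C@]2(C)[C@H](OC(=O)/C(C)=C\C)[C@@H]1OC(=O)/C(C)=C\C | target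

**Step count and risks**

Total: 14 steps. Longest linear sequence: 12 steps from 4-iodotoluene (steps 1, 2, 4–8, 10–14). Steps 3 and 9 prepare the silyl chloride and the aldehyde.

Step 6. The chain may be carried poorly: bromine abstraction at the hindered α-silyl vinyl bromide may be slow, or the vinyl radical may be reduced before it closes. At the temperature the chain needs, the dienyl bis-silyl ether could then aromatise or dimerise instead of cyclising.
- Fallback: form the same kind of radical by addition instead of halogen abstraction, at room temperature. It sets out from 3 and returns at 9.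
- Silylation of 3 at C6–O (Et3N, CH2Cl2, −78 °C) with chloro(ethynyl)dimethylsilane F1, made from ethynylmagnesium bromide and an excess of Me2SiCl2, should give (1S,6R)-6-{[ethynyl(dimethyl)silyl]oxy}-2-methylcyclohexa-2,4-dien-1-ol F2.
- TBSOTf/2,6-lutidine then gives its C5 tert-butyldimethylsilyl ether F3.
- Bu3SnH with Et3B/air in toluene at room temperature adds a stannyl radical to the alkyne terminus; the α-silyl β-stannyl vinyl radical closes 5-exo onto C1 and the allyl radical is reduced at C2 (hydrostannylative cyclisation). This gives the C14-tributylstannyl derivative of the oxasilolane F4 as a mixture of alkene isomers.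
- One equivalent of HCl in Et2O/CH2Cl2 at −78 °C protonates the tin-bearing carbon and expels tin, which gives 9.

Step 10. Facial selectivity at the aldehyde may be poor, because ligand control can be eroded by the adjacent C1 stereocentre and the bulky C6 silyl ether, or the sense of induction may be opposite to that wanted.
- Fallback: set C8 by reagent-controlled reduction instead of addition. It sets out from 12 and 14 and returns at 15.
- The ligand-free coupling (CrCl2, NiCl2 cat., DMSO, rt) gives 15 together with its C8 epimer, (3R)-2-[(1S,5S,6R)-5,6-bis{[tert-butyl(dimethyl)silyl]oxy}-4-methylcyclohex-3-en-1-yl]-6-methylhepta-1,5-dien-3-ol F5.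
- Dess–Martin oxidation of the mixture gives the single enone 2-[(1S,5S,6R)-5,6-bis{[tert-butyl(dimethyl)silyl]oxy}-4-methylcyclohex-3-en-1-yl]-6-methylhepta-1,5-dien-3-one F6.
- Reduction with (R)-2-methyl-CBS-oxazaborolidine and catecholborane in toluene at −78 °C, with the branched alkenyl group as the large substituent, should give the 8S alcohol 15. Catecholborane is chosen so that the alkenes are not hydroborated.

Step 14. Acylation of the second, more hindered hydroxyl of the cis-diol may stall, and the heating needed to force it may isomerise the Z-enoate to the tiglate.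
- Fallback: build the Z-alkenes on esters that are already in place. It sets out from 18 and arrives at 21.
- DCC/DMAP esterification of both hydroxyls with 2-[bis(2,2,2-trifluoroethoxy)phosphoryl]propanoic acid gives the bis{2-[bis(2,2,2-trifluoroethoxy)phosphoryl]propanoate} of 18 F7.
- Twofold Still–Gennari olefination with acetaldehyde (KN(SiMe3)2, 18-crown-6, THF, −78 °C) should then give both (Z)-2-methylbut-2-enoates and so 21. The phosphonate protons are far more acidic than those of the acetate, so the C8 ester should be untouched.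

**Further compounds**

F1 | step 6 | chloro(ethynyl)dimethylsilane | C#C[Si](C)(C)Cl
F2 | step 6 | (1S,6R)-6-{[ethynyl(dimethyl)silyl]oxy}-2-methylcyclohexa-2,4-dien-1-ol | C1=CC=C(C)[C@H](O)[C@@H]1O[Si](C)(C)C#C
F3 | step 6 | tert-butyl{[(1S,6R)-6-{[ethynyl(dimethyl)silyl]oxy}-2-methylcyclohexa-2,4-dien-1-yl]oxy}dimethylsilane | C1=CC=C(C)[C@H](O[Si](C)(C)C(C)(C)C)[C@@H]1O[Si](C)(C)C#C
F4 | step 6 | (3aR,7S,7aR)-7-[(tert-butyldimethylsilyl)oxy]-2,2,6-trimethyl-3-[(tributylstannyl)methylidene]-2,3,3a,4,7,7a-hexahydro-1,2-benzoxasilole (alkene isomers) | CCCC[Sn](CCCC)(CCCC)C=C1[C@@H]2CC=C(C)[C@H](O[Si](C)(C)C(C)(C)C)[C@@H]2O[Si]1(C)C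
F5 | step 10 | (3R)-2-[(1S,5S,6R)-5,6-bis{[tert-butyl(dimethyl)silyl]oxy}-4-methylcyclohex-3-en-1-yl]-6-methylhepta-1,5-dien-3-ol | C=C([C@@H](CC=C(C)C)O)[C@@H]1CC=C(C)[C@H](O[Si](C)(C)C(C)(C)C)[C@@H]1O[Si](C)(C)C(C)(C)C
F6 | step 10 | 2-[(1S,5S,6R)-5,6-bis{[tert-butyl(dimethyl)silyl]oxy}-4-methylcyclohex-3-en-1-yl]-6-methylhepta-1,5-dien-3-one | C=C(C(=O)CC=C(C)C)[C@@H]1CC=C(C)[C@H](O[Si](C)(C)C(C)(C)C)[C@@H]1O[Si](C)(C)C(C)(C)C
F7 | step 14 | bis{2-[bis(2,2,2-trifluoroethoxy)phosphoryl]propanoate} of 18 (phosphonate α-carbons unassigned) | C=C([C@H](CC=C(C)C)OC(C)=O)[C@@H]1C[C@@H]2O[C@]2(C)[C@H](OC(=O)C(C)P(=O)(OCC(F)(F)F)OCC(F)(F)F)[C@@H]1OC(=O)C(C)P(=O)(OCC(F)(F)F)OCC(F)(F)F
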